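**Retrosynthetic overview**

1. The target comes from hydroxy enone 23 by 1,2-reduction from the convex face, acetylation of both secondary alcohols, desilylation and formylation of the primary allylic alcohol.
2. 23 comes from the tricyclic β-keto δ-lactone 21 by saponification and decarboxylation: the tether carbon leaves as CO2 and the ring B hydroxyl is set free.
3. 21 comes from the monocyclic enal 19 by a tandem intramolecular Michael addition/Horner–Wadsworth–Emmons olefination that closes the lactone bridge and ring A together. The enabling feature is that in the ring B enal the carbinol carbon C4 lies 1,3 to the enal β-carbon C2 and the formyl carbon hangs on the adjacent C1, so a γ-phosphono β-keto ester on the C4 oxygen reaches C2 through a six-membered lactone and then finds the aldehyde at six-ring distance.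
4. 19 comes from ring B enal 15, made by ring-closing metathesis of triene 11; 11 comes from syn-carbocupration/methylation of ynoate 7 (fixes the tetrasubstituted alkene geometry); 7 comes from a catalytic syn-crotylboration of alkynal 2 (sets the methyl and carbinol centers).
5. Ring order: ring B (step 5), then the temporary lactone and ring A in one operation (step 11).

Key step: step 11

Remark: ring B positions are counted from the formyl-bearing carbon (C1) through the β-carbon (C2), the methyl carbon (C3), the carbinol carbon (C4) and C5 to the alkylidene carbon (C6); 8 and 16 are taken as purchasable; 17–20 are epimer mixtures at the carbon α to phosphorus, which becomes sp2 in step 11.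

**Route**

Step 1
Reactants: 1 4-(trimethylsilyl)but-3-yn-1-ol
Product: 2 4-(trimethylsilyl)but-3-ynal
Conditions: Dess–Martin periodinane, NaHCO3, CH2Cl2, 0 °C; used crude at once
Reagents that add atoms: none
Why: Dess–Martin oxidation of a primary alcohol under buffered conditions should give the β,γ-alkynal without isomerisation to the allenal; no stereocenter is formed.

Step 2
Reactants: 2 4-(trimethylsilyl)but-3-ynal; 3 (Z)-crotylboronic acid pinacol ester
Product: 5 (3R,4R)-3-methyl-7-(trimethylsilyl)hept-1-en-6-yn-4-ol, via pinacol borate ester 4 (not isolated)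
Conditions: (S)-TRIP (5 mol %, antipode chosen for si-face attack), 4 Å MS, toluene, −30 °C; then aq. NaHCO3
Reagents that add atoms: none
Why: Chiral-phosphoric-acid-catalysed crotylboration through a closed chair transition state, in which the (Z)-crotyl boronate should give the 3,4-syn adduct and the catalyst should direct attack to the si face of the aldehyde, sets the methyl (C3) and carbinol (C4) centers of ring B.

Step 3
Reactants: 5 (3R,4R)-3-methyl-7-(trimethylsilyl)hept-1-en-6-yn-4-ol
Product: 7 methyl (5R,6R)-5-[(methoxycarbonyl)oxy]-6-methyloct-7-en-2-ynoate, via dilithium alkoxide acetylide 6 (not isolated)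
Conditions: MeLi·LiBr (2.2 equiv), THF, 0 °C → rt; then ClCO2Me (2.5 equiv), −78 → 0 °C
Reagents that add atoms: methyl chloroformate COC(=O)Cl
Why: Methyllithium deprotonates the alcohol and cleaves the alkynyl C–Si bond (desilylative lithiation), and methyl chloroformate then acylates the acetylide carbon and the alkoxide oxygen in the same flask; no stereocenter is touched.

Step 4
Reactants: 7 methyl (5R,6R)-5-[(methoxycarbonyl)oxy]-6-methyloct-7-en-2-ynoate; 8 2-bromo-3,3-diethoxyprop-1-ene
Product: 11 methyl (2E,5R,6R)-3-(3,3-diethoxyprop-1-en-2-yl)-5-[(methoxycarbonyl)oxy]-2,6-dimethylocta-2,7-dienoate, via lithium divinylcuprate 9 (not isolated), via alkenylcopper adduct 10 (not isolated)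
Conditions: 8 (2.2 equiv), t-BuLi (4.4 equiv), Et2O, −78 °C; CuI (1.1 equiv), Me2S, −60 °C; 7, THF, −78 °C; MeI (10 equiv), HMPA, −78 → −30 °C; aq. NH4Cl
Reagents that add atoms: iodomethane CI
Why: syn-Carbocupration of a 2-alkynoate by a lithium diorganocuprate at −78 °C followed by C-methylation of the configurationally stable alkenylcopper with retention should place the new alkenyl group cis to the methyl and the CH2 branch cis to the ester, which fixes the geometry of the tetrasubstituted alkene.

Step 5
Reactants: 11 methyl (2E,5R,6R)-3-(3,3-diethoxyprop-1-en-2-yl)-5-[(methoxycarbonyl)oxy]-2,6-dimethylocta-2,7-dienoate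
Product: 12 methyl (2E)-2-[(4R,5R)-2-(diethoxymethyl)-5-[(methoxycarbonyl)oxy]-4-methylcyclohex-2-en-1-ylidene]propanoate
Conditions: second-generation Grubbs catalyst RuCl2(=CHPh)(PCy3)(H2IMes) (5–10 mol %), toluene, 60 °C
Reagents that add atoms: none
Why: Ring-closing metathesis between the monosubstituted vinyl group and the 1,1-disubstituted alkene should close six-membered ring B with a trisubstituted endocyclic alkene, while the tetrasubstituted enoate is inert to the catalyst and keeps its geometry.

Step 6
Reactants: 12 methyl (2E)-2-[(4R,5R)-2-(diethoxymethyl)-5-[(methoxycarbonyl)oxy]-4-methylcyclohex-2-en-1-ylidene]propanoate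
Product: 13 (1R,2R,5E)-4-(diethoxymethyl)-5-(1-hydroxypropan-2-ylidene)-2-methylcyclohex-3-en-1-ol
Conditions: i-Bu2AlH (6 equiv), CH2Cl2, −78 → 0 °C; aq. potassium sodium tartrate
Reagents that add atoms: none
Why: i-Bu2AlH should reduce the hindered unsaturated ester in the 1,2-sense to the allylic alcohol and cleave the methyl carbonate reductively, leaving the acetal and the alkene geometry untouched.

Step 7
Reactants: 13 (1R,2R,5E)-4-(diethoxymethyl)-5-(1-hydroxypropan-2-ylidene)-2-methylcyclohex-3-en-1-ol
Product: 14 (1R,2R,5E)-5-{1-[(tert-butyldiphenylsilyl)oxy]propan-2-ylidene}-4-(diethoxymethyl)-2-methylcyclohex-3-en-1-ol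
Conditions: t-BuPh2SiCl (1.05 equiv), imidazole, CH2Cl2, 0 °C
Reagents that add atoms: tert-butyl(chloro)diphenylsilane CC(C)(C)[Si](Cl)(c1ccccc1)c1ccccc1
Why: Silylation with the bulky chlorosilane should be selective for the primary allylic alcohol over the hindered secondary alcohol.

Step 8
Reactants: 14 (1R,2R,5E)-5-{1-[(tert-butyldiphenylsilyl)oxy]propan-2-ylidene}-4-(diethoxymethyl)-2-methylcyclohex-3-en-1-ol
Product: 15 (3R,4R,6E)-6-{1-[(tert-butyldiphenylsilyl)oxy]propan-2-ylidene}-4-hydroxy-3-methylcyclohex-1-ene-1-carbaldehyde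
Conditions: PPTS (cat.), acetone/H2O 10:1, rt
Reagents that add atoms: water O
Why: Mild acid-catalysed hydrolysis of an α,β-unsaturated diethyl acetal, which is far more labile than the primary silyl ether, should release the ring B enal.

Step 9
Reactants: 16 diethyl [(2,2-dimethyl-4-oxo-4H-1,3-dioxin-6-yl)methyl]phosphonate
Product: 17 diethyl [1-(2,2-dimethyl-4-oxo-4H-1,3-dioxin-6-yl)ethyl]phosphonate (racemic)
Conditions: NaH (1.05 equiv), THF, 0 °C; MeI (1.05 equiv)
Reagents that add atoms: iodomethane CI
Why: C-alkylation of the phosphonate-stabilised vinylogous ester carbanion with iodomethane; the new center is racemic and is lost in step 11.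

Step 10
Reactants: 15 (3R,4R,6E)-6-{1-[(tert-butyldiphenylsilyl)oxy]propan-2-ylidene}-4-hydroxy-3-methylcyclohex-1-ene-1-carbaldehyde; 17 diethyl [1-(2,2-dimethyl-4-oxo-4H-1,3-dioxin-6-yl)ethyl]phosphonate
Product: 19 (1R,2R,5E)-5-{1-[(tert-butyldiphenylsilyl)oxy]propan-2-ylidene}-4-formyl-2-methylcyclohex-3-en-1-yl 4-(diethoxyphosphoryl)-3-oxopentanoate, via acylketene 18 (not isolated)
Conditions: 17 (1.5 equiv), toluene, 110 °C
Reagents that add atoms: none
Why: Thermal retro-[4+2] cleavage of the dioxinone releases acetone and an acylketene that is trapped by the secondary alcohol (acylketene acylation) to give the β-keto ester without touching any stereocenter.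

Step 11
Reactants: 19 (1R,2R,5E)-5-{1-[(tert-butyldiphenylsilyl)oxy]propan-2-ylidene}-4-formyl-2-methylcyclohex-3-en-1-yl 4-(diethoxyphosphoryl)-3-oxopentanoate
Product: 21 tricyclic enone δ-lactone (ring A 2-methylcyclohex-2-enone cis-fused to ring B and bridged from the ketone α-carbon through a lactone carbonyl to the ring B oxygen), via bridged Michael adduct 20 (not isolated)
Conditions: LiCl (5 equiv), DBU (2 equiv), MeCN (0.005 M), 0 °C → rt
Reagents that add atoms: none
Why: DBU/LiCl forms the lithium-chelated β-keto ester enolate, which adds to the enal β-carbon C2 of ring B (intramolecular Michael addition) to give 20; the α-phosphonyl carbanion of the same chain then attacks the formyl group on the neighbouring C1 and loses diethyl phosphate (intramolecular Horner–Wadsworth–Emmons olefination), so the new C–C single bond at C2 and the trisubstituted enone C=C of ring A are made in one flask. The closest known reaction type is the tandem Michael/intramolecular Wittig or Horner–Wadsworth–Emmons cyclohexenone annulation of γ-phosphoranylidene or γ-phosphono acetoacetates with enals, here run with the donor tethered as an ester. The δ-lactone closes by 6-exo-trig conjugate addition (a 2-oxabicyclo[3.3.1]nonan-3-one) and ring A closes by 6-exo-trig carbanion addition to the C=O followed by syn-elimination. The new stereocenter at C2 is set by the tether, which can only deliver carbon to the face that carries the C4 oxygen (trans to the C3 methyl); C1 is an epimerisable aldehyde α-carbon and only the epimer with the formyl group cis to the axial keto ester arm can reach the phosphonate carbon, which fixes the cis ring fusion; the lactone α-carbon is fixed by the rings and is removed in step 12. The step needs 1,4- rather than 1,2-addition, ring closure rather than oligomerisation and no migration of the exocyclic alkene: the six-membered tether geometry and high dilution should secure the first two, and the third is favoured because the resting anion is the β-dicarbonyl enolate and the olefination is irreversible under weakly basic conditions.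

Step 12
Reactants: 21 tricyclic enone δ-lactone
Product: 23 (4aS,5E,7R,8R,8aS)-5-{1-[(tert-butyldiphenylsilyl)oxy]propan-2-ylidene}-7-hydroxy-3,8-dimethyl-4a,5,6,7,8,8a-hexahydronaphthalen-2(1H)-one, via keto acid 22 (not isolated)
Conditions: LiOH (3 equiv), THF/H2O 3:1, 0 °C → rt; then AcOH to pH 4, 40 °C
Reagents that add atoms: none
Why: Saponification of the strained β-keto δ-lactone and decarboxylation of the β-keto acid on mild acidification (ketonic cleavage) should remove the tether carbon as CO2 and free the ring B hydroxyl, while the β-dicarbonyl enolate as resting anion protects the ring-fusion centers from epimerisation.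

Step 13
Reactants: 23 (4aS,5E,7R,8R,8aS)-5-{1-[(tert-butyldiphenylsilyl)oxy]propan-2-ylidene}-7-hydroxy-3,8-dimethyl-4a,5,6,7,8,8a-hexahydronaphthalen-2(1H)-one
Product: 24 (2R,4aS,5E,7R,8R,8aS)-5-{1-[(tert-butyldiphenylsilyl)oxy]propan-2-ylidene}-3,8-dimethyl-1,2,4a,5,6,7,8,8a-octahydronaphthalene-2,7-diol
Conditions: NaBH4, CeCl3·7H2O, MeOH, −78 °C
Reagents that add atoms: none
Why: Luche 1,2-reduction, in which hydride should add from the convex face of the cis-fused bicycle (away from ring B, whose C8 carbon is axial on ring A), places the new hydroxyl on the concave face as required (2R).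

Step 14
Reactants: 24 (2R,4aS,5E,7R,8R,8aS)-5-{1-[(tert-butyldiphenylsilyl)oxy]propan-2-ylidene}-3,8-dimethyl-1,2,4a,5,6,7,8,8a-octahydronaphthalene-2,7-diol
Product: 25 (2R,4aS,5E,7R,8R,8aS)-5-{1-[(tert-butyldiphenylsilyl)oxy]propan-2-ylidene}-3,8-dimethyl-1,2,4a,5,6,7,8,8a-octahydronaphthalene-2,7-diyl diacetate
Conditions: Ac2O, pyridine, DMAP (cat.), CH2Cl2, rt
Reagents that add atoms: acetic anhydride CC(=O)OC(C)=O
Why: DMAP-catalysed acetylation of both secondary alcohols with retention at both carbinol centers.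

Step 15
Reactants: 25 (2R,4aS,5E,7R,8R,8aS)-5-{1-[(tert-butyldiphenylsilyl)oxy]propan-2-ylidene}-3,8-dimethyl-1,2,4a,5,6,7,8,8a-octahydronaphthalene-2,7-diyl diacetate
Product: 26 (2R,4aS,5E,7R,8R,8aS)-5-(1-hydroxypropan-2-ylidene)-3,8-dimethyl-1,2,4a,5,6,7,8,8a-octahydronaphthalene-2,7-diyl diacetate
Conditions: Bu4NF (1.2 equiv), AcOH (1.2 equiv), THF, 0 °C → rt
Reagents that add atoms: none
Why: Fluoride cleavage of the Si–O bond, buffered with acetic acid so that the acetates are neither cleaved nor migrated.

Step 16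
Reactants: 26 (2R,4aS,5E,7R,8R,8aS)-5-(1-hydroxypropan-2-ylidene)-3,8-dimethyl-1,2,4a,5,6,7,8,8a-octahydronaphthalene-2,7-diyl diacetate
Product: 27 CNP0262962.1, (2R,4aS,5E,7R,8R,8aS)-5-[1-(formyloxy)propan-2-ylidene]-3,8-dimethyl-1,2,4a,5,6,7,8,8a-octahydronaphthalene-2,7-diyl diacetate
Conditions: HCO2H (1.5 equiv), DCC (1.5 equiv), DMAP (cat.), CH2Cl2, 0 °C
Reagents that add atoms: formic acid OC=O
Why: Carbodiimide-mediated (Steglich-type) formylation of the primary allylic alcohol under neutral conditions should leave the two acetates and the skipped diene untouched.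

**Compound list**

1 | 4-(trimethylsilyl)but-3-yn-1-ol | C[Si](C)(C)C#CCCO | starting material
2 | 4-(trimethylsilyl)but-3-ynal | C[Si](C)(C)C#CCC=O | intermediate
3 | (Z)-crotylboronic acid pinacol ester | C/C=C\CB1OC(C)(C)C(C)(C)O1 | starting material
4 | 2-{[(3R,4R)-3-methyl-7-(trimethylsilyl)hept-1-en-6-yn-4-yl]oxy}-4,4,5,5-tetramethyl-1,3,2-dioxaborolane (pinacol borate ester) | C=C[C@@H](C)[C@H](OB1OC(C)(C)C(C)(C)O1)CC#C[Si](C)(C)C | intermediate
5 | (3R,4R)-3-methyl-7-(trimethylsilyl)hept-1-en-6-yn-4-ol | C=C[C@@H](C)[C@H](O)CC#C[Si](C)(C)C | intermediate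
6 | dilithium (3R,4R)-3-methylhept-1-en-6-yn-7-id-4-olate (dilithium alkoxide acetylide) | [Li+].[Li+].C=C[C@@H](C)[C@H]([O-])CC#[C-] | intermediate
7 | methyl (5R,6R)-5-[(methoxycarbonyl)oxy]-6-methyloct-7-en-2-ynoate | C=C[C@@H](C)[C@H](OC(=O)OC)CC#CC(=O)OC | intermediate
8 | 2-bromo-3,3-diethoxyprop-1-ene | C=C(Br)C(OCC)OCC | starting material
9 | lithium bis(3,3-diethoxyprop-1-en-2-yl)cuprate (lithium divinylcuprate) | [Li+].C=C([Cu-]C(=C)C(OCC)OCC)C(OCC)OCC | intermediate
10 | alkenylcopper adduct of 7 (lithium cuprate with copper on the ester α-carbon, cis to the new alkenyl group) | [Li+].C=C[C@@H](C)[C@H](OC(=O)OC)C/C(=C(/[Cu-]C(=C)C(OCC)OCC)C(=O)OC)C(=C)C(OCC)OCC | intermediate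
11 | methyl (2E,5R,6R)-3-(3,3-diethoxyprop-1-en-2-yl)-5-[(methoxycarbonyl)oxy]-2,6-dimethylocta-2,7-dienoate | C=C[C@@H](C)[C@H](OC(=O)OC)C/C(=C(/C)C(=O)OC)C(=C)C(OCC)OCC | intermediate
12 | methyl (2E)-2-[(4R,5R)-2-(diethoxymethyl)-5-[(methoxycarbonyl)oxy]-4-methylcyclohex-2-en-1-ylidene]propanoate | CCOC(OCC)C1=C[C@@H](C)[C@H](OC(=O)OC)C/C1=C(/C)C(=O)OC | intermediate
13 | (1R,2R,5E)-4-(diethoxymethyl)-5-(1-hydroxypropan-2-ylidene)-2-methylcyclohex-3-en-1-ol | CCOC(OCC)C1=C[C@@H](C)[C@H](O)C/C1=C(/C)CO | intermediate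
14 | (1R,2R,5E)-5-{1-[(tert-butyldiphenylsilyl)oxy]propan-2-ylidene}-4-(diethoxymethyl)-2-methylcyclohex-3-en-1-ol | CCOC(OCC)C1=C[C@@H](C)[C@H](O)C/C1=C(/C)CO[Si](c2ccccc2)(c3ccccc3)C(C)(C)C | intermediate
15 | (3R,4R,6E)-6-{1-[(tert-butyldiphenylsilyl)oxy]propan-2-ylidene}-4-hydroxy-3-methylcyclohex-1-ene-1-carbaldehyde | O=CC1=C[C@@H](C)[C@H](O)C/C1=C(/C)CO[Si](c2ccccc2)(c3ccccc3)C(C)(C)C | intermediate
16 | diethyl [(2,2-dimethyl-4-oxo-4H-1,3-dioxin-6-yl)methyl]phosphonate | CCOP(=O)(OCC)CC1=CC(=O)OC(C)(C)O1 | starting material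
17 | diethyl [1-(2,2-dimethyl-4-oxo-4H-1,3-dioxin-6-yl)ethyl]phosphonate (racemic) | CCOP(=O)(OCC)C(C)C1=CC(=O)OC(C)(C)O1 | intermediate
18 | diethyl (3,5-dioxopent-4-en-2-yl)phosphonate (acylketene) | CCOP(=O)(OCC)C(C)C(=O)C=C=O | intermediate
19 | (1R,2R,5E)-5-{1-[(tert-butyldiphenylsilyl)oxy]propan-2-ylidene}-4-formyl-2-methylcyclohex-3-en-1-yl 4-(diethoxyphosphoryl)-3-oxopentanoate (epimers at the P-bearing carbon) | O=CC1=C[C@@H](C)[C@H](OC(=O)CC(=O)C(C)P(=O)(OCC)OCC)C/C1=C(/C)CO[Si](c2ccccc2)(c3ccccc3)C(C)(C)C | intermediate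
20 | bridged Michael adduct: 2-oxabicyclo[3.3.1]nonan-3-one with the 2-(diethoxyphosphoryl)propanoyl group on the lactone α-carbon, the formyl group on the adjacent ring B carbon (cis epimer drawn), the methyl on the one-carbon bridge and the silyloxy-alkylidene on ring B | O=C[C@H]1/C(=C(\C)CO[Si](c2ccccc2)(c4ccccc4)C(C)(C)C)C[C@H]3OC(=O)[C@@H](C(=O)C(C)P(=O)(OCC)OCC)[C@@H]1[C@H]3C | intermediate
21 | tricyclic enone δ-lactone: cis-fused 3,8-dimethyl-hexahydronaphthalen-2-one with the lactone carbonyl bridging C1 and the C7 oxygen and the (E)-silyloxy-alkylidene at C5 | O=C1C(C)=C[C@H]2/C(=C(\C)CO[Si](c4ccccc4)(c5ccccc5)C(C)(C)C)C[C@H]3OC(=O)[C@@H]1[C@@H]2[C@H]3C | intermediate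
22 | β-keto acid from lactone opening (2-oxo-1-carboxylic acid of 23; C1 enolisable and not defined) | O=C1C(C(=O)O)[C@@H]2[C@@H](C)[C@H](O)C/C(=C(/C)CO[Si](c3ccccc3)(c4ccccc4)C(C)(C)C)[C@@H]2C=C1C | intermediate
23 | (4aS,5E,7R,8R,8aS)-5-{1-[(tert-butyldiphenylsilyl)oxy]propan-2-ylidene}-7-hydroxy-3,8-dimethyl-4a,5,6,7,8,8a-hexahydronaphthalen-2(1H)-one | O=C1C[C@@H]2[C@@H](C)[C@H](O)C/C(=C(/C)CO[Si](c3ccccc3)(c4ccccc4)C(C)(C)C)[C@@H]2C=C1C | intermediate
24 | (2R,4aS,5E,7R,8R,8aS)-5-{1-[(tert-butyldiphenylsilyl)oxy]propan-2-ylidene}-3,8-dimethyl-1,2,4a,5,6,7,8,8a-octahydronaphthalene-2,7-diol | O[C@@H]1C[C@@H]2[C@@H](C)[C@H](O)C/C(=C(/C)CO[Si](c3ccccc3)(c4ccccc4)C(C)(C)C)[C@@H]2C=C1C | intermediate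
25 | (2R,4aS,5E,7R,8R,8aS)-5-{1-[(tert-butyldiphenylsilyl)oxy]propan-2-ylidene}-3,8-dimethyl-1,2,4a,5,6,7,8,8a-octahydronaphthalene-2,7-diyl diacetate | CC(=O)O[C@@H]1C[C@@H]2[C@@H](C)[C@H](OC(C)=O)C/C(=C(/C)CO[Si](c3ccccc3)(c4ccccc4)C(C)(C)C)[C@@H]2C=C1C | intermediate
26 | (2R,4aS,5E,7R,8R,8aS)-5-(1-hydroxypropan-2-ylidene)-3,8-dimethyl-1,2,4a,5,6,7,8,8a-octahydronaphthalene-2,7-diyl diacetate | CC(=O)O[C@@H]1C[C@@H]2[C@@H](C)[C@H](OC(C)=O)C/C(=C(/C)CO)[C@@H]2C=C1C | intermediate
27 | CNP0262962.1, (2R,4aS,5E,7R,8R,8aS)-5-[1-(formyloxy)propan-2-ylidene]-3,8-dimethyl-1,2,4a,5,6,7,8,8a-octahydronaphthalene-2,7-diyl diacetate | CC(=O)O[C@@H]1C[C@@H]2[C@@H](C)[C@H](OC(C)=O)C/C(=C(/C)COC=O)[C@@H]2C=C1C | target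

**Count and risks**

Total step count: 16. Longest linear sequence: 15 steps (steps 1–8 and 10–16); step 9 is a one-step branch.

Steps most likely to fail:

Step 11. The enal may be slow to reach the diaxial conformation that the bridged Michael addition needs. Base-induced γ-deprotonation with loss of the acyloxy group (a vinylogous β-elimination that leads towards aromatisation of ring B) may compete. Allylic 1,3-strain between the formyl group and the alkylidene methyl may retard the olefination, so that the aldehyde enolises and the exocyclic alkene drifts into conjugation. The fallback gives up the tether and sets out from 15. Intermolecular Michael addition of tert-butyl 3-oxopentanoate (Cs2CO3 cat., MeCN, 0 °C), expected anti to the C3 methyl, should give the Michael adduct tert-butyl 2-[(1R,5R,6R)-2-formyl-5-hydroxy-6-methyl-3-(silyloxy-alkylidene)cyclohexyl]-3-oxopentanoate F1. Treatment with p-TsOH in toluene at 70 °C should then effect aldol condensation with loss of 2-methylpropene and CO2 (the known cyclohexenone annulation of β-keto esters with enals). This returns to the route at 23, with the cis ring fusion now resting on equilibration of the aldehyde α-carbon before ring closure.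

Step 4. The alkenylcopper may be protonated instead of methylated, or may lose its configuration through the allenoate on warming, which would erode the alkene geometry. The fallback sets out from 7 (with cuprate 9). The adduct is quenched at −78 °C with I2 to give methyl (2Z,5R,6R)-3-(3,3-diethoxyprop-1-en-2-yl)-2-iodo-5-[(methoxycarbonyl)oxy]-6-methylocta-2,7-dienoate F2. Stereoretentive Negishi coupling with MeZnCl and Pd(PPh3)4 in THF then returns to the route at 11.

Step 12. Saponification of the enolised β-keto lactone may be slow, with retro-Claisen opening of ring A or base-mediated migration of the skipped diene taking over. The fallback sets out from 21. Ring-opening transesterification with allyl alcohol (DMAP cat., toluene, 90 °C) should give allyl (4aS,5E,7R,8R,8aS)-5-{1-[(tert-butyldiphenylsilyl)oxy]propan-2-ylidene}-7-hydroxy-3,8-dimethyl-2-oxo-1,2,4a,5,6,7,8,8a-octahydronaphthalene-1-carboxylate F3. Deallylation and decarboxylation with zerovalent palladium (Pd(PPh3)4, morpholine, THF, rt; Tsuji–Trost type) under neutral conditions then returns to the route at 23.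

Further compounds
F1 | step 11 | tert-butyl 2-[(1R,5R,6R)-3-{1-[(tert-butyldiphenylsilyl)oxy]propan-2-ylidene}-2-formyl-5-hydroxy-6-methylcyclohexyl]-3-oxopentanoate (formyl-bearing and keto ester carbons not defined) | CCC(=O)C(C(=O)OC(C)(C)C)[C@@H]1[C@@H](C)[C@H](O)C/C(=C(/C)CO[Si](c2ccccc2)(c3ccccc3)C(C)(C)C)C1C=O
F2 | step 4 | methyl (2Z,5R,6R)-3-(3,3-diethoxyprop-1-en-2-yl)-2-iodo-5-[(methoxycarbonyl)oxy]-6-methylocta-2,7-dienoate | C=C[C@@H](C)[C@H](OC(=O)OC)C/C(=C(/I)C(=O)OC)C(=C)C(OCC)OCC
F3 | step 12 | allyl (4aS,5E,7R,8R,8aS)-5-{1-[(tert-butyldiphenylsilyl)oxy]propan-2-ylidene}-7-hydroxy-3,8-dimethyl-2-oxo-1,2,4a,5,6,7,8,8a-octahydronaphthalene-1-carboxylate (C1 not defined) | O=C1C(C(=O)OCC=C)[C@@H]2[C@@H](C)[C@H](O)C/C(=C(/C)CO[Si](c3ccccc3)(c4ccccc4)C(C)(C)C)[C@@H]2C=C1C
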